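**Plan**

1. Retrosynthesis: remove the C6 4‑hydroxybenzoate and the C8–C9 epoxide, cut the isopropyl group from C4 (C4 ketone), take C6/C7 back to an ene‑1,2‑dione, then cut C1–C10 and C6–C7 of the seven‑membered ring together. This leaves a cyclopentenyl acylsilane (C6–C5=C1) and the enolate of methyl vinyl ketone (C7–C10).
2. Forward: the five‑membered ring comes first (from 2‑bromo‑3‑methylcyclopentenone). The seven‑membered ring is fused on in one operation by a Brook rearrangement‑mediated (3+4) annulation. Then follow the C8 methyl (enol triflate coupling), the C7 oxygen (SeO2), the diol, the isopropyl group, the ester and the epoxide.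
3. Enabling feature: the C5=C1 double bond of the five‑membered ring is conjugated to the C6 acylsilane carbonyl. Enolate addition at C6, 1,2‑Brook shift and closure on the C8 ketone give a cis‑1,2‑dialkenylcyclopropanolate in which C1 and C10 are 1,6‑related, so an anionic oxy‑Cope shift closes the ring C5–C6–C7–C8–C9–C10–C1.
4. Stereochemistry: the C4 carbinol (CBS reduction) is the only external source. Its silyl ether steers C1 in the key step and H‑5 on ketonization; the free C4 hydroxyl then relays by directed hydride delivery to C6 and on to C7, and is erased by oxidation. The C1 methyl then steers isopropyl addition to C4 and, together with the C7 silyl ether, the epoxidation.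
5. Helpers taken out again: the C4 OTBS stereocentre, the C8 enol triflate, the C6/C7 phenylboronate, the C7 OTES group and the aryl OTBS group.

Key step: step 5

Remark: daucane locants are used throughout (C1 = methyl‑bearing ring‑fusion carbon, C2/C3 = CH2 of the five‑membered ring, C4 = carbinol carbon of the five‑membered ring, C5 = ring‑fusion CH, C6 to C10 around the seven‑membered ring from C5 to C1); β is the face of the C1 methyl, α the opposite face. The target then has 4β‑OH, 4α‑isopropyl, 5α‑H, 6α‑ester, 7β‑OH and an 8α,9α‑epoxide.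
Assumption: 2‑bromo‑3‑methylcyclopent‑2‑en‑1‑one, 2‑(trimethylsilyloxy)buta‑1,3‑diene and 4‑[(tert‑butyldimethylsilyl)oxy]benzoic acid are purchased.

**Step 1**
Reactants: 1 2‑bromo‑3‑methylcyclopent‑2‑en‑1‑one
Product: 2 (S)‑2‑bromo‑3‑methylcyclopent‑2‑en‑1‑ol
Conditions: (R)‑2‑methyl‑CBS‑oxazaborolidine (0.1 equiv), BH3·SMe2, THF, −20 °C; MeOH quench
Reagents that add atoms: none
Why: Corey–Bakshi–Shibata reduction; the 2‑bromo substituent makes the alkenyl side the large group, so the (R)‑catalyst should give the (S)‑carbinol, which is C4 of the target with its oxygen on the future β face.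

**Step 2**
Reactants: 2 (S)‑2‑bromo‑3‑methylcyclopent‑2‑en‑1‑ol
Product: 3 (S)‑[(2‑bromo‑3‑methylcyclopent‑2‑en‑1‑yl)oxy](tert‑butyl)dimethylsilane
Conditions: TBSCl, imidazole, DMF, rt
Reagents that add atoms: tert‑butyldimethylsilyl chloride CC(C)(C)[Si](C)(C)Cl
Why: standard silylation; the bulky silyl ether is the steering group for the key step and migrates from O to C only slowly in the alkenyllithium of step 3.

**Step 3**
Reactants: 3 (S)‑[(2‑bromo‑3‑methylcyclopent‑2‑en‑1‑yl)oxy](tert‑butyl)dimethylsilane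
Product: 5 (S)‑[5‑(tert‑butyldimethylsilyloxy)‑2‑methylcyclopent‑1‑en‑1‑yl](morpholin‑4‑yl)methanone, via vinyllithium 4 (not isolated)
Conditions: t‑BuLi (2.1 equiv), Et2O, −78 °C; then cannulate into 4‑morpholinecarbonyl chloride, THF, −78 → 0 °C
Reagents that add atoms: 4‑morpholinecarbonyl chloride O=C(Cl)N1CCOCC1
Why: bromine–lithium exchange followed by acylation of the alkenyllithium with a carbamoyl chloride introduces C6 as a morpholine amide; the low temperature suppresses retro‑Brook silyl migration and C4 is not touched.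

**Step 4**
Reactants: 5 (S)‑[5‑(tert‑butyldimethylsilyloxy)‑2‑methylcyclopent‑1‑en‑1‑yl](morpholin‑4‑yl)methanone
Product: 6 (S)‑[5‑(tert‑butyldimethylsilyloxy)‑2‑methylcyclopent‑1‑en‑1‑yl][dimethyl(phenyl)silyl]methanone
Conditions: PhMe2SiLi, THF, −78 °C; aq NH4Cl
Reagents that add atoms: dimethylphenylsilyllithium [Li][Si](C)(C)c1ccccc1
Why: acylsilane synthesis by silyllithium addition to a morpholine amide, whose tetrahedral adduct collapses only on work‑up; the β,β‑disubstituted alkene disfavours 1,4‑addition.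

**Step 5**
Reactants: 6 (S)‑[5‑(tert‑butyldimethylsilyloxy)‑2‑methylcyclopent‑1‑en‑1‑yl][dimethyl(phenyl)silyl]methanone; 7 2‑(trimethylsilyloxy)buta‑1,3‑diene
Product: 11 4β‑(tert‑butyldimethylsilyloxy)‑6‑[dimethyl(phenyl)silyloxy]‑1β‑methylbicyclo[5.3.0]deca‑5,8‑dien‑8‑yl trifluoromethanesulfonate (daucane locants), via lithium butadienolate 8 (not isolated), via cyclopropanediolate 9 (not isolated), via ring‑expanded enolate 10 (not isolated)
Conditions: 7, MeLi, THF, 0 °C → rt; then −78 °C, add 6, −78 → 0 °C; then −78 °C, Comins' reagent, → 0 °C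
Reagents that add atoms: N‑(5‑chloropyridin‑2‑yl)‑1,1,1‑trifluoro‑N‑(trifluoromethylsulfonyl)methanesulfonamide (Comins' reagent) FC(F)(F)S(=O)(=O)N(c1ccc(Cl)cn1)S(=O)(=O)C(F)(F)F
Why: Enolate 8 adds to the acylsilane carbonyl (C6–C7 bond), the alkoxide triggers a 1,2‑Brook shift of silicon from C6 to oxygen and the α‑siloxy allyl anion closes on the C8 ketone to give the cis‑1,2‑dialkenylcyclopropane‑1,2‑diol derivative 9, whose anionic oxy‑Cope rearrangement through a boat transition state forms C1–C10, cleaves C6–C8 and leaves enolate 10 regiospecifically toward C9, where it is trapped as the enol triflate. The closest known reaction type is the Brook rearrangement‑mediated [3+4] annulation of α,β‑unsaturated acylsilanes with lithium enolates of alkenyl methyl ketones. The three‑membered ring closes by 3‑exo‑trig carbanion addition and the seven‑membered ring by [3,3]‑sigmatropic ring expansion, while the five‑membered ring is carried through intact. The new quaternary stereocentre C1 is controlled by C4: in the boat transition state the C4 substituent on the inner face of the cyclopentene points at C9–H, so H sits inside and OTBS outside, C10 bonds to C1 anti to OTBS, and the C1 methyl (the Z substituent) ends cis to the C4 oxygen. The step needs regioselectivity (C6 to the enolate carbon, C1 to the vinyl terminus), which the mechanism fixes, and facial selectivity, which the H/OTBS size difference and reversible cyclopropanolate formation should secure; the oxyanion acceleration is relied on to overcome the slow Cope shift of a fully substituted alkene terminus.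

**Step 6**
Reactants: 11 4β‑(tert‑butyldimethylsilyloxy)‑6‑[dimethyl(phenyl)silyloxy]‑1β‑methylbicyclo[5.3.0]deca‑5,8‑dien‑8‑yl trifluoromethanesulfonate
Product: 13 4β‑hydroxy‑1β,8‑dimethyl‑5αH‑bicyclo[5.3.0]dec‑8‑en‑6‑one (daucane locants), via methylated bis‑silyl diene 12 (not isolated)
Conditions: MeZnCl, Pd(PPh3)4 (5 mol %), THF, 50 °C; then 0 °C, HF·pyridine, pyridine, → rt
Reagents that add atoms: methylzinc chloride C[Zn]Cl
Why: Negishi coupling of the enol triflate places the C8 methyl on the C8=C9 alkene; buffered fluoride then cleaves the silyl enol ether and the C4 silyl ether, and ketonization should protonate C5 from the α face, opposite both the C1 methyl and the C4 silyloxy group, giving the trans ring fusion without moving the β,γ‑alkene into conjugation.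

**Step 7**
Reactants: 13 4β‑hydroxy‑1β,8‑dimethyl‑5αH‑bicyclo[5.3.0]dec‑8‑en‑6‑one
Product: 14 4β‑hydroxy‑1β,8‑dimethyl‑5αH‑bicyclo[5.3.0]dec‑8‑ene‑6,7‑dione (daucane locants)
Conditions: SeO2 (1.3 equiv), 1,4‑dioxane, H2O (2 equiv), pyridine (cat.), 70 °C
Reagents that add atoms: selenium dioxide O=[Se]=O
Why: Riley oxidation; C7 is both the only α‑methylene of the C6 ketone and the ring allylic CH2 on the more substituted alkene carbon, so the ketone and allylic pathways of SeO2 converge on C7 to give the ene‑1,2‑dione.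

**Step 8**
Reactants: 14 4β‑hydroxy‑1β,8‑dimethyl‑5αH‑bicyclo[5.3.0]dec‑8‑ene‑6,7‑dione
Product: 15 1β,8‑dimethyl‑5αH‑bicyclo[5.3.0]dec‑8‑ene‑4β,6α,7β‑triol (daucane locants)
Conditions: Me4NBH(OAc)3 (6 equiv), MeCN/AcOH 1:1, −30 °C → rt
Reagents that add atoms: none
Why: Saksena–Evans hydroxyl‑directed reduction used twice in one flask: the C4 alkoxyborohydride delivers hydride to C6 from the β face (1,3‑anti, 6α‑OH), which is possible only in the trans‑fused C5 epimer where the C4 hydroxyl and C6 are cis on the five‑membered ring, and the new C6 alkoxyborohydride then delivers hydride to the C7 enone carbonyl from the α face (trans‑1,2‑diol, 7β‑OH).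

**Step 9**
Reactants: 15 1β,8‑dimethyl‑5αH‑bicyclo[5.3.0]dec‑8‑ene‑4β,6α,7β‑triol
Product: 18 6α,7β‑dihydroxy‑1β,8‑dimethyl‑5αH‑bicyclo[5.3.0]dec‑8‑en‑4‑one (daucane locants), via phenylboronate 16 (not isolated), via keto phenylboronate 17 (not isolated)
Conditions: PhB(OH)2 (1.05 equiv), 4 Å MS, CH2Cl2, rt; then Dess–Martin periodinane, NaHCO3, 0 °C → rt; then pinacol, THF/H2O, rt
Reagents that add atoms: none
Why: a temporary cyclic phenylboronate can form only across the vicinal trans C6/C7 diol (the C4 and C6 hydroxyls are anti and cannot be bridged), so Dess–Martin oxidation takes the C4 carbinol alone and pinacol transesterification frees the diol; the helper stereocentre is erased under base‑free conditions that should not epimerize H‑5.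

**Step 10**
Reactants: 18 6α,7β‑dihydroxy‑1β,8‑dimethyl‑5αH‑bicyclo[5.3.0]dec‑8‑en‑4‑one
Product: 19 dauc‑8‑ene‑4β,6α,7β‑triol (4α‑isopropyl, 5α‑H)
Conditions: iPrMgCl (5 equiv), CeCl3 (5 equiv), THF, −78 → −40 °C; aq NH4Cl
Reagents that add atoms: isopropylmagnesium chloride CC(C)[Mg]Cl
Why: Imamoto organocerium addition, weakly basic so that enolization, reduction and retro‑aldol opening of the alkoxides are suppressed; the nucleophile should attack the C4 ketone of the trans‑fused bicycle from the α face, opposite the pseudo‑axial C1 methyl (as with angular‑methyl hydrindanones), giving 4β‑OH and 4α‑isopropyl.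

**Step 11**
Reactants: 19 dauc‑8‑ene‑4β,6α,7β‑triol
Product: 20 7β‑(triethylsilyloxy)dauc‑8‑ene‑4β,6α‑diol
Conditions: TESCl (1.1 equiv), imidazole, CH2Cl2, −20 → 0 °C
Reagents that add atoms: triethylsilyl chloride CC[Si](Cl)(CC)CC
Why: selective silylation of the allylic C7 hydroxyl; the C6 hydroxyl is flanked by C5, which carries two quaternary neighbours, and the C4 hydroxyl is tertiary.

**Step 12**
Reactants: 20 7β‑(triethylsilyloxy)dauc‑8‑ene‑4β,6α‑diol; 21 4‑[(tert‑butyldimethylsilyl)oxy]benzoic acid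
Product: 22 4β‑hydroxy‑7β‑(triethylsilyloxy)dauc‑8‑en‑6α‑yl 4‑(tert‑butyldimethylsilyloxy)benzoate
Conditions: 21, 2,4,6‑trichlorobenzoyl chloride, Et3N, toluene, rt; then 20, DMAP, 40 °C
Reagents that add atoms: none
Why: Yamaguchi esterification of the only remaining secondary hydroxyl (C6); the tertiary C4 hydroxyl does not acylate and no stereocentre is involved.

**Step 13**
Reactants: 22 4β‑hydroxy‑7β‑(triethylsilyloxy)dauc‑8‑en‑6α‑yl 4‑(tert‑butyldimethylsilyloxy)benzoate
Product: 23 8α,9α‑epoxy‑4β‑hydroxy‑7β‑(triethylsilyloxy)daucan‑6α‑yl 4‑(tert‑butyldimethylsilyloxy)benzoate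
Conditions: mCPBA, NaHCO3, CH2Cl2, 0 °C
Reagents that add atoms: 3‑chloroperoxybenzoic acid OOC(=O)c1cccc(Cl)c1
Why: Prilezhaev epoxidation of the trisubstituted C8=C9 alkene from the α face, anti to the β silyloxy group at C7 and the β methyl at C1; no free allylic hydroxyl is present to direct the peracid to the other face.

**Step 14**
Reactants: 23 8α,9α‑epoxy‑4β‑hydroxy‑7β‑(triethylsilyloxy)daucan‑6α‑yl 4‑(tert‑butyldimethylsilyloxy)benzoate
Product: 24 8α,9α‑epoxy‑4β,7β‑dihydroxydaucan‑6α‑yl 4‑hydroxybenzoate (CNP0290052.1)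
Conditions: Bu4NF, AcOH (1:1), THF, 0 °C → rt
Reagents that add atoms: none
Why: fluoride desilylation removes the aryl TBS ether and the C7 TES ether; the acetic acid buffer should suppress O6→O7 acyl migration and Payne rearrangement of the epoxy alcohol, and no stereocentre is touched.

**Compound list**

1 | 2‑bromo‑3‑methylcyclopent‑2‑en‑1‑one | O=C1CCC(C)=C1Br | starting material
2 | (S)‑2‑bromo‑3‑methylcyclopent‑2‑en‑1‑ol | O[C@H]1CCC(C)=C1Br | intermediate
3 | (S)‑[(2‑bromo‑3‑methylcyclopent‑2‑en‑1‑yl)oxy](tert‑butyl)dimethylsilane | CC(C)(C)[Si](C)(C)O[C@H]1CCC(C)=C1Br | intermediate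
4 | (S)‑[5‑(tert‑butyldimethylsilyloxy)‑2‑methylcyclopent‑1‑en‑1‑yl]lithium (not isolated) | CC(C)(C)[Si](C)(C)O[C@H]1CCC(C)=C1[Li] | intermediate
5 | (S)‑[5‑(tert‑butyldimethylsilyloxy)‑2‑methylcyclopent‑1‑en‑1‑yl](morpholin‑4‑yl)methanone | CC(C)(C)[Si](C)(C)O[C@H]1CCC(C)=C1C(=O)N2CCOCC2 | intermediate
6 | (S)‑[5‑(tert‑butyldimethylsilyloxy)‑2‑methylcyclopent‑1‑en‑1‑yl][dimethyl(phenyl)silyl]methanone | CC(C)(C)[Si](C)(C)O[C@H]1CCC(C)=C1C(=O)[Si](C)(C)c2ccccc2 | intermediate
7 | 2‑(trimethylsilyloxy)buta‑1,3‑diene | C=CC(=C)O[Si](C)(C)C | starting material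
8 | lithium buta‑1,3‑dien‑2‑olate (not isolated) | [Li+].[O-]C(=C)C=C | intermediate
9 | lithium cyclopropanolate carrying the cyclopentenyl group and OSiMe2Ph on one carbon and vinyl and O⁻ on the neighbouring carbon, the two alkenyl groups cis (not isolated) | [Li+].CC(C)(C)[Si](C)(C)O[C@H]1CCC(C)=C1[C@]3(O[Si](C)(C)c2ccccc2)C[C@]3([O-])C=C | intermediate
10 | lithium C8 enolate (C8=C9) of the ring‑expanded 5–7 bicycle, 4β‑OTBS, 6‑OSiMe2Ph enol ether (not isolated) | [Li+].CC(C)(C)[Si](C)(C)O[C@H]1CC[C@]2(C)CC=C([O-])CC(O[Si](C)(C)c3ccccc3)=C21 | intermediate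
11 | 4β‑(tert‑butyldimethylsilyloxy)‑6‑[dimethyl(phenyl)silyloxy]‑1β‑methylbicyclo[5.3.0]deca‑5,8‑dien‑8‑yl trifluoromethanesulfonate (daucane locants) | CC(C)(C)[Si](C)(C)O[C@H]1CC[C@]2(C)CC=C(OS(=O)(=O)C(F)(F)F)CC(O[Si](C)(C)c3ccccc3)=C21 | intermediate
12 | 4β‑(tert‑butyldimethylsilyloxy)‑6‑[dimethyl(phenyl)silyloxy]‑1β,8‑dimethylbicyclo[5.3.0]deca‑5,8‑diene (not isolated) | CC(C)(C)[Si](C)(C)O[C@H]1CC[C@]2(C)CC=C(C)CC(O[Si](C)(C)c3ccccc3)=C21 | intermediate
13 | 4β‑hydroxy‑1β,8‑dimethyl‑5αH‑bicyclo[5.3.0]dec‑8‑en‑6‑one | O[C@H]1CC[C@]2(C)CC=C(C)CC(=O)[C@H]21 | intermediate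
14 | 4β‑hydroxy‑1β,8‑dimethyl‑5αH‑bicyclo[5.3.0]dec‑8‑ene‑6,7‑dione | O[C@H]1CC[C@]2(C)CC=C(C)C(=O)C(=O)[C@H]21 | intermediate
15 | 1β,8‑dimethyl‑5αH‑bicyclo[5.3.0]dec‑8‑ene‑4β,6α,7β‑triol | O[C@H]1CC[C@]2(C)CC=C(C)[C@@H](O)[C@H](O)[C@H]21 | intermediate
16 | cyclic 6α,7β‑O‑phenylboronate of 15 (not isolated) | O[C@H]1CC[C@]2(C)CC=C(C)[C@@H](O3)[C@H](OB3c4ccccc4)[C@H]21 | intermediate
17 | C4 ketone of boronate 16 (not isolated) | O=C1CC[C@]2(C)CC=C(C)[C@@H](O3)[C@H](OB3c4ccccc4)[C@H]21 | intermediate
18 | 6α,7β‑dihydroxy‑1β,8‑dimethyl‑5αH‑bicyclo[5.3.0]dec‑8‑en‑4‑one | O=C1CC[C@]2(C)CC=C(C)[C@@H](O)[C@H](O)[C@H]21 | intermediate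
19 | dauc‑8‑ene‑4β,6α,7β‑triol | CC(C)[C@]1(O)CC[C@]2(C)CC=C(C)[C@@H](O)[C@H](O)[C@H]21 | intermediate
20 | 7β‑(triethylsilyloxy)dauc‑8‑ene‑4β,6α‑diol | CC(C)[C@]1(O)CC[C@]2(C)CC=C(C)[C@@H](O[Si](CC)(CC)CC)[C@H](O)[C@H]21 | intermediate
21 | 4‑[(tert‑butyldimethylsilyl)oxy]benzoic acid | CC(C)(C)[Si](C)(C)Oc1ccc(cc1)C(=O)O | starting material
22 | 4β‑hydroxy‑7β‑(triethylsilyloxy)dauc‑8‑en‑6α‑yl 4‑(tert‑butyldimethylsilyloxy)benzoate | CC(C)[C@]1(O)CC[C@]2(C)CC=C(C)[C@@H](O[Si](CC)(CC)CC)[C@H](OC(=O)c3ccc(O[Si](C)(C)C(C)(C)C)cc3)[C@H]21 | intermediate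
23 | 8α,9α‑epoxy‑4β‑hydroxy‑7β‑(triethylsilyloxy)daucan‑6α‑yl 4‑(tert‑butyldimethylsilyloxy)benzoate | CC(C)[C@]1(O)CC[C@]2(C)C[C@@H]3O[C@]3(C)[C@@H](O[Si](CC)(CC)CC)[C@H](OC(=O)c4ccc(O[Si](C)(C)C(C)(C)C)cc4)[C@H]21 | intermediate
24 | 8α,9α‑epoxy‑4β,7β‑dihydroxydaucan‑6α‑yl 4‑hydroxybenzoate (CNP0290052.1) | CC(C)[C@]1(O)CC[C@]2(C)C[C@@H]3O[C@]3(C)[C@@H](O)[C@H](OC(=O)c3ccc(O)cc3)[C@H]21 | target

**Count and risks**

Total step count: 14. Longest linear sequence: 14 steps (from 1 to 24); 7 and 21 enter as purchased partners.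

Steps most likely to fail:

Step 5. The oxy‑Cope shift of cyclopropanolate 9 may stall because the C1 terminus is fully substituted and carries a Z methyl, so that 9 reverts or fragments instead of expanding. The facial preference at C1 may also be low, and enolate 10 may equilibrate toward C7 before triflation. The fallback sets out from amide 5 and comes back at 13, building the same two bonds one after the other. Amide 5 is treated with 2‑methylallylmagnesium chloride (THF, −78 → 0 °C; the morpholine amide stops at the ketone) to give the cross‑conjugated dienone F1. A Hosomi–Sakurai conjugate allylation (allyltrimethylsilane, TiCl4, CH2Cl2, −78 °C) adds the allyl group to C1 anti to the C4 silyloxy group, and kinetic protonation of the enolate at C5 gives the allyl ketone F2 with the quaternary centre in place. Ring‑closing metathesis between the allyl and 2‑methylallyl groups (second‑generation Grubbs catalyst, CH2Cl2, 40 °C) closes the seven‑membered ring at C8=C9 to give the silyl ether F3, and HF·pyridine removes the silyl group to reach 13.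

Step 7. Under the hot, weakly acidic Riley conditions the β‑hydroxy ketone may dehydrate toward C4=C5, H‑5 may epimerize, and SeO2 may also attack the other allylic positions (C10 and the C8 methyl). The fallback sets out from 13 and comes back at 14. The dianion is formed with LiN(SiMe3)2 (2.5 equiv, THF, −78 °C; kinetic deprotonation at C7) and oxidized with 2‑(phenylsulfonyl)‑3‑phenyloxaziridine (Davis reagent) to the α‑hydroxy ketone F4 (both C7 epimers serve). The α‑ketol alone is then oxidized with Cu(OAc)2 under air in MeOH, which leaves the isolated C4 carbinol untouched, to give 14.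

Step 8. Undirected hydride attack on the very electrophilic 1,2‑dione and epimerization at C5 through the diosphenol tautomer may erode the hydroxyl relay. The fallback sets out from 14 and comes back at 15, reversing the order of the two reductions. Luche reduction (NaBH4, CeCl3·7H2O, MeOH, −78 °C) takes the conjugated C7 carbonyl first; attack from the α face, where only H‑5 is 1,3‑related while the β face carries the C1 methyl, should give the pseudo‑equatorial 7β‑hydroxy ketone F5. The C6 ketone, now flanked by two β hydroxyls (C4 and C7), is then reduced from the β face with Me4NBH(OAc)3 in MeCN/AcOH to give 15.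

**Further compounds**

F1 | step 5 | (S)‑1‑[5‑(tert‑butyldimethylsilyloxy)‑2‑methylcyclopent‑1‑en‑1‑yl]‑3‑methylbut‑3‑en‑1‑one | CC(C)(C)[Si](C)(C)O[C@H]1CCC(C)=C1C(=O)CC(C)=C
F2 | step 5 | 1‑[2‑allyl‑5‑(tert‑butyldimethylsilyloxy)‑2‑methylcyclopentyl]‑3‑methylbut‑3‑en‑1‑one (allyl anti to OTBS, acyl group cis to OTBS) | CC(C)(C)[Si](C)(C)O[C@H]1CC[C@](C)(CC=C)[C@H]1C(=O)CC(C)=C
F3 | step 5 | 4β‑(tert‑butyldimethylsilyloxy)‑1β,8‑dimethyl‑5αH‑bicyclo[5.3.0]dec‑8‑en‑6‑one (daucane locants) | CC(C)(C)[Si](C)(C)O[C@H]1CC[C@]2(C)CC=C(C)CC(=O)[C@H]21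
F4 | step 7 | 4β,7‑dihydroxy‑1β,8‑dimethyl‑5αH‑bicyclo[5.3.0]dec‑8‑en‑6‑one (C7 epimers) | O[C@H]1CC[C@]2(C)CC=C(C)C(O)C(=O)[C@H]21
F5 | step 8 | 4β,7β‑dihydroxy‑1β,8‑dimethyl‑5αH‑bicyclo[5.3.0]dec‑8‑en‑6‑one | O[C@H]1CC[C@]2(C)CC=C(C)[C@@H](O)C(=O)[C@H]21
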